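**Retrosynthetic overview**
- Target ⇒ its 12-oxo analogue (a β-keto lactone); the last step is a hydroxyl-directed syn-1,3 reduction that sets C12.
- Key disconnection C12–C13: an acyl radical/acyl–nickel species from a C12 aldehyde (acyl anion equivalent) is joined to an α-bromo-β-hydroxy lactone (enolonium equivalent); both carbons are electrophilic in the free fragments.
- C12 aldehyde ⇐ andrographolide by oxidative excision of its lactone at C12=C13; this supplies C3, C4, C5, C9, C10 and the exo-methylene.
- Bromolactone ⇐ (S)-3-hydroxy-γ-butyrolactone; this supplies C14, and C13 settles trans to it.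
- Rings: the decalin (rings A and B) comes intact from andrographolide and the lactone (ring C) intact from the hydroxybutyrolactone; no ring is formed, the two are only joined.

Assumption: andrographolide (bulk Andrographis paniculata extract, >98 %) counts as a cheap commercial starting material; labdane numbering is used for the side chain (C12 carbinol, C13/C14 lactone stereocentres, C15 OCH2, C16 lactone C=O).

**Step 1**
Reactants: 1 andrographolide
Product: 3 C12 aldehyde (3,19-dihydroxy-13,14,15,16-tetranor-ent-labd-8(17)-en-12-al), via 12,13-diol 2 (not isolated)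
Conditions: KMnO4 (0.7 equiv), acetone–H2O, −10 °C; then NaIO4, H2O, 0 °C → rt
Reagents that add atoms: potassium permanganate, [K+].[O-][Mn](=O)(=O)=O
Why: KMnO4 syn-dihydroxylation followed by NaIO4 glycol cleavage – KMnO4 is an ambiphilic oxidant not slowed by the conjugated carbonyl at C12=C13, the 8(17)-exo-methylene is shielded by C20 and the C9 side chain, and the 3,19-diol (a 1,3-diol) is inert to NaIO4; no stereocentre is made, C3, C4, C5, C9 and C10 are carried over from 1.

**Step 2**
Reactants: 4 (S)-3-hydroxy-γ-butyrolactone
Product: 5 (3S,4R)-3-bromo-4-hydroxyoxolan-2-one (trans)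
Conditions: LiN(iPr)2 (2.2 equiv), THF, −78 °C; CBr4, −78 °C; AcOH quench at −78 °C
Reagents that add atoms: carbon tetrabromide, BrC(Br)(Br)Br
Why: Fráter–Seebach-type alkoxide/enolate dianion chemistry – bromine enters anti to the C4 alkoxide to give the trans bromohydrin; the C3 configuration is erased in step 3 and the C4 centre (later C14) is untouched.

**Step 3 (key step)**
Reactants: 3 C12 aldehyde; 5 (3S,4R)-3-bromo-4-hydroxyoxolan-2-one
Product: 6 12-oxo β-keto lactone, (3R,4S)-4-hydroxy-3-(decalinylacetyl)oxolan-2-one
Conditions: (Bu4N)4[W10O32] (2 mol %), NiBr2(dme) (10 mol %), 4,4′-di-tert-butyl-2,2′-bipyridine (12 mol %), K2HPO4 (1.5 equiv), 5 (1.5 equiv), MeCN, 390 nm LED, 25 °C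
Reagents that add atoms: none
Why: Proposed new method: extension of nickel/decatungstate aldehyde C–H acylation (closest known type: acylation of α-bromo esters and aryl halides by aldehydes under nickel/[W10O32]4− dual catalysis) to a secondary α-bromo lactone – the photoexcited [W10O32]4− anion abstracts the formyl hydrogen of 3 to give a nucleophilic acyl radical (an acyl anion equivalent at C12), nickel captures it together with the C13 radical released from the C–Br bond of 5 (an enolonium equivalent), and reductive elimination joins two carbons that are both electrophilic in the free fragments; C13 of the β-keto lactone is epimerisable and settles trans to the C14 hydroxyl carried in from 4.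

**Step 4**
Reactants: 6 12-oxo β-keto lactone
Product: 7 target (CNP0113086.2)
Conditions: Et2BOMe (4 equiv), THF–MeOH 4:1, −78 °C; NaBH4, −78 °C; AcOH, then MeOH co-evaporation
Reagents that add atoms: none
Why: Narasaka–Prasad syn-1,3 reduction – Et2BOMe ties the C14 hydroxyl and the C12 ketone into a six-membered boron chelate (C15 and C16 equatorial, trans-fused to the lactone) and external hydride adds axially to give the 12,14-syn diol, i.e. 12S; the lactone and the exo-methylene are inert to NaBH4 at −78 °C.

**Compound list**
1 | andrographolide | C=C1CC[C@@H]2[C@](C)(CO)[C@H](O)CC[C@@]2(C)[C@@H]1C/C=C1/C(=O)OC[C@H]1O | starting material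
2 | 12,13-diol (12,13-dihydroxy-12,13-dihydroandrographolide; C12/C13 configuration not defined, both centres are destroyed) | C=C1CC[C@@H]2[C@](C)(CO)[C@H](O)CC[C@@]2(C)[C@@H]1CC(O)C1(O)C(=O)OC[C@H]1O | intermediate
3 | C12 aldehyde, 2-[(1R,4aS,5R,6R,8aS)-6-hydroxy-5-(hydroxymethyl)-5,8a-dimethyl-2-methylidenedecahydronaphthalen-1-yl]acetaldehyde | C=C1CC[C@@H]2[C@](C)(CO)[C@H](O)CC[C@@]2(C)[C@@H]1CC=O | intermediate
4 | (S)-3-hydroxy-γ-butyrolactone, (4S)-4-hydroxyoxolan-2-one | O=C1C[C@H](O)CO1 | starting material
5 | (3S,4R)-3-bromo-4-hydroxyoxolan-2-one (trans) | Br[C@@H]1C(=O)OC[C@H]1O | intermediate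
6 | 12-oxo β-keto lactone, (3R,4S)-4-hydroxy-3-{[(1R,4aS,5R,6R,8aS)-6-hydroxy-5-(hydroxymethyl)-5,8a-dimethyl-2-methylidenedecahydronaphthalen-1-yl]acetyl}oxolan-2-one | C=C1CC[C@@H]2[C@](C)(CO)[C@H](O)CC[C@@]2(C)[C@@H]1CC(=O)[C@@H]1C(=O)OC[C@H]1O | intermediate
7 | target, (3S,4S)-4-hydroxy-3-{(1S)-1-hydroxy-2-[(1R,4aS,5R,6R,8aS)-6-hydroxy-5-(hydroxymethyl)-5,8a-dimethyl-2-methylidenedecahydronaphthalen-1-yl]ethyl}oxolan-2-one | C=C1CC[C@@H]2[C@](C)(CO)[C@H](O)CC[C@@]2(C)[C@@H]1C[C@H](O)[C@@H]1C(=O)OC[C@H]1O | target

**Step count**
Total steps: 4. Longest linear sequence: 3 (steps 1, 3, 4); step 2 is a one-step side branch.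

**Steps most likely to fail, with fallbacks**

Step 3 (key coupling). Risks are hydrogen abstraction at carbinol or allylic C–H instead of the formyl C–H, β-hydroxide loss from the C13–nickel species, and dehydration of 6 to an acylbutenolide. The fallback sets out from 3 and comes back at 6. Oxidise 3 with NaClO2/NaH2PO4/2-methyl-2-butene to the C12 carboxylic acid F2. Convert it with N,N′-dicyclohexylcarbodiimide and pyridine-2-thiol into the S-(pyridin-2-yl) thioester F3. Couple F3 with 5 under reductive nickel catalysis (NiCl2(dme), 4,4′-di-tert-butyl-2,2′-bipyridine, Zn, DMA, 25 °C). The acyl–nickel species from C–S oxidative addition to zerovalent nickel is again the acyl anion equivalent, and the C13 radical of 5 the enolonium equivalent, so the same C12–C13 bond forms without any hydrogen-atom abstraction.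

Step 1 (chemoselective cleavage). The risk is competing oxidation of the 8(17)-exo-methylene and over-oxidation of 3 to the acid. The fallback sets out from 1 and comes back at 3. Oxidise only the allylic C14 hydroxyl of 1 with activated MnO2 (acetone, 25 °C) to 14-dehydroandrographolide F1. Its alkylidene-tetronic acid unit is then cleaved by retro-Knoevenagel hydrolysis in THF/aqueous NaHCO3 (water adds to C12, retro-aldol expels the tetronate), giving 3 with no alkene oxidation at all.

Step 4 (reduction). Risks are C13 epimerisation through a cis-fused chelate, incomplete syn selectivity, and dehydration of 6. The fallback sets out from 6 and comes back at 7. Reduce 6 with a ketoreductase panel (NADPH recycled by glucose/glucose dehydrogenase, pH 7 phosphate buffer with 10 % DMSO, 30 °C). The enzyme rather than the C14 hydroxyl then fixes the C12 configuration, and C13 is funnelled by dynamic kinetic resolution under neutral conditions (no new compound: F0).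

**Further compounds**
F1 | step 1 | 14-dehydroandrographolide (E-alkylidene furan-2,4-dione) | C=C1CC[C@@H]2[C@](C)(CO)[C@H](O)CC[C@@]2(C)[C@@H]1C/C=C1/C(=O)OCC1=O
F2 | step 3 | C12 carboxylic acid, 2-[(1R,4aS,5R,6R,8aS)-6-hydroxy-5-(hydroxymethyl)-5,8a-dimethyl-2-methylidenedecahydronaphthalen-1-yl]acetic acid | C=C1CC[C@@H]2[C@](C)(CO)[C@H](O)CC[C@@]2(C)[C@@H]1CC(=O)O
F3 | step 3 | S-(pyridin-2-yl) thioester of F2 | C=C1CC[C@@H]2[C@](C)(CO)[C@H](O)CC[C@@]2(C)[C@@H]1CC(=O)Sc1ccccn1
F0 | step 4 | none | none
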